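A direct plan would take 1-(2-hydroxy-4,5-dimethoxyphenyl)ethan-1-one A1 through amide-acetal condensation and acid cyclisation to 6,7-dimethoxy-4H-chromen-4-one A2 and so close ring C first, then zincate C2–H of A2 with TMPZnCl·LiCl (TMP = 2,2,6,6-tetramethylpiperidin-1-yl) to the chromon-2-ylzinc chloride A3 and couple A3 with 1-iodo-2,3,4-trimethoxybenzene A4 on Pd(OAc)2 and SPhos.
It would be short and free of stereochemical issues, but its weak points would be:
- the C2–H zincation, whose choice of C2 over C3 would hang on the absence of a Lewis acid and whose product could add to unreacted A2 or be protonated back to it;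
- the final C2–aryl cross-coupling, slow for the electron-rich, ortho-substituted A4 and run on all of the precious chromone;
- the separate making of bare A2 from A1, an operation that brings in nothing of ring B and leaves the plan linear.

**Plan of the new route**
The retrosynthesis cuts three bonds of ring C at once, C4a–C4, C4–C3 and O1–C2, so that C4 and its oxygen come from carbon monoxide.
Ring A with O1 comes from 3,4-dimethoxyphenol 1 by way of its ortho iodide 2; C3, C2 and ring B come from 2,3,4-trimethoxybenzaldehyde 3 by way of alkyne 4.
The enabling feature is that the ketone carbon C4 is a single carbon on C4a, ortho to the O1-bearing C8a, and is flanked by the C2=C3 unit, which has the oxidation level of an alkyne.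
Rings A and B are bought; ring C arises last and only in the final step, by 6-endo closure of O1 on C2.
No chromone is ever metallated and the C2–aryl bond is never made, since it is already present in 4; the route is convergent, with one step to each partner.

Key step: step 3

Remark: the target has no stereocentre, so no configuration has to be set; the only stereodescriptor in the route is the E double bond of a transient enaminone.

Step 1
Reactants: 1 3,4-dimethoxyphenol
Product: 2 2-iodo-4,5-dimethoxyphenol
Conditions: NIS (1.0 equiv), MeCN, −10 → 0 °C, dark, 1 h; aq Na2S2O3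
Reagents that add atoms: N-iodosuccinimide (NIS), O=C1CCC(=O)N1I
Why: Electrophilic aromatic iodination in which the hydroxyl group (ortho) and the 3-methoxy group (para) both direct to C6, while C2 between two oxygens is hindered, so the iodine should enter only at the carbon that becomes C4a.

Step 2
Reactants: 3 2,3,4-trimethoxybenzaldehyde
Product: 4 1-ethynyl-2,3,4-trimethoxybenzene
Conditions: dimethyl (1-diazo-2-oxopropyl)phosphonate (1.3 equiv), K2CO3 (2 equiv), MeOH, 0 → 20 °C, 12 h
Reagents that add atoms: dimethyl (1-diazo-2-oxopropyl)phosphonate, CC(=O)C(=[N+]=[N-])P(=O)(OC)OC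
Why: Seyferth–Gilbert homologation in the Ohira–Bestmann form, in which methanolysis of the acetyl group frees the diazomethylphosphonate anion, this olefinates the aldehyde, and loss of N2 with 1,2-hydrogen shift of the alkylidene carbene gives the terminal alkyne under mild base that leaves the methyl ethers alone.

Step 3
Reactants: 2 2-iodo-4,5-dimethoxyphenol; 4 1-ethynyl-2,3,4-trimethoxybenzene
Product: 7 6,7-dimethoxy-2-(2,3,4-trimethoxyphenyl)-4H-chromen-4-one, via ynone 5 (not isolated), via enaminone 6 (not isolated)
Conditions: 2 (1.0 equiv), 4 (1.2 equiv), PdCl2(dppf) (dppf = 1,1'-bis(diphenylphosphino)ferrocene; 2 mol %), CO (20 bar), Et2NH (solvent), 120 °C, 2–4 h, autoclave, no copper salt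
Reagents that add atoms: carbon monoxide, [C-]#[O+]; diethylamine, CCNCC (its atoms enter 6 only and leave again on ring closure)
Why: Zerovalent palladium, formed in the flask from PdCl2(dppf), inserts into the C–I bond of 2, CO inserts into the electron-rich aryl–palladium bond to give an aroylpalladium iodide, and copper-free alkynylation by 4 with reductive elimination gives ynone 5, which makes the C4a–C4 and C4–C3 bonds. Diethylamine then adds to the ynone to give the push-pull enaminone 6, and the ortho phenol attacks its β-carbon (the future C2) and expels diethylamine, an addition–elimination that closes ring C in the 6-endo-trig mode by the O1–C2 bond. The closest known reaction type is the palladium-catalysed carbonylative Sonogashira coupling–annulation of 2-iodophenols with terminal alkynes under CO in a secondary amine. No stereocentre is formed. Two selectivities are needed: carbonylative over direct coupling (which would lead to a 2-arylbenzofuran) is secured by the CO pressure, the absence of copper and the fast CO insertion of an electron-rich arylpalladium species, and 6-endo over 5-exo closure (which would give the aurone) is secured by the amine, since in 6 only the carbon bearing nitrogen is electrophilic. The free phenol needs no protection because it is the ring-closing nucleophile, and the five methyl ethers are inert.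

**Compound list**
1 | 3,4-dimethoxyphenol | COc1ccc(O)cc1OC | starting material
2 | 2-iodo-4,5-dimethoxyphenol | COc1cc(O)c(I)cc1OC | intermediate
3 | 2,3,4-trimethoxybenzaldehyde | COc1ccc(C=O)c(OC)c1OC | starting material
4 | 1-ethynyl-2,3,4-trimethoxybenzene | COc1ccc(C#C)c(OC)c1OC | intermediate
5 | 1-(2-hydroxy-4,5-dimethoxyphenyl)-3-(2,3,4-trimethoxyphenyl)prop-2-yn-1-one | COc1cc(O)c(C(=O)C#Cc2ccc(OC)c(OC)c2OC)cc1OC | intermediate
6 | (E)-3-(diethylamino)-1-(2-hydroxy-4,5-dimethoxyphenyl)-3-(2,3,4-trimethoxyphenyl)prop-2-en-1-one | CCN(CC)/C(=C/C(=O)c1cc(OC)c(OC)cc1O)c1ccc(OC)c(OC)c1OC | intermediate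
7 | 6,7-dimethoxy-2-(2,3,4-trimethoxyphenyl)-4H-chromen-4-one | COc1cc2oc(-c3ccc(OC)c(OC)c3OC)cc(=O)c2cc1OC | target

Total step count: 3. Longest linear sequence: 2 steps (1 → 2 → 7 or 3 → 4 → 7).

**Steps most likely to fail**

Step 3. The aroylpalladium intermediate may be intercepted by diethylamine (aminocarbonylation to a salicylamide), CO insertion may lag behind alkynylation (direct coupling and closure to a benzofuran), or oxidative addition into the electron-rich iodophenol may be slow. The fallback brings in C4 as an aldehyde carbon instead of CO. Setting out from 1, magnesium-mediated ortho-formylation (MgCl2, Et3N, paraformaldehyde, MeCN, reflux) would give 2-hydroxy-4,5-dimethoxybenzaldehyde F1 as the carrier of C4. The magnesium phenoxide of F1 (i-PrMgCl, THF, 0 °C) would take up the lithium acetylide made from 4 (n-BuLi, THF, −78 °C) to give racemic 2-[1-hydroxy-3-(2,3,4-trimethoxyphenyl)prop-2-yn-1-yl]-4,5-dimethoxyphenol F2 after aqueous work-up. MnO2 (CH2Cl2, 20 °C) would oxidise the benzylic propargylic alcohol of F2 to the ketone, and the fallback comes back to the route at 5, which Et2NH (EtOH, 60 °C) would take through 6 to 7.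

Step 1. The very electron-rich phenol may be oxidised by the iodinating agent (quinone formation) or iodinated twice. The fallback masks the phenol before halogenation. Setting out from 1, acetylation (Ac2O, pyridine, 20 °C) would give 3,4-dimethoxyphenyl acetate F3 and so remove the free phenol that could be oxidised to a quinone. Iodination of F3 para to the 3-methoxy group (I2, CF3CO2Ag, CHCl3, 0 °C) would give 2-iodo-4,5-dimethoxyphenyl acetate F4 with the same regiochemistry as in step 1, and methanolysis of F4 (K2CO3, MeOH, 0 °C) comes back to the route at 2.

Step 2. Addition of the diazophosphonate anion to the electron-rich, ortho-substituted aldehyde may be slow, so that the reagent is used up by methanolysis and protonation before it olefinates. The fallback is a two-stage Corey–Fuchs sequence. Setting out from 3, dibromo-olefination (CBr4, PPh3, CH2Cl2, 0 °C) would give 1-(2,2-dibromoethenyl)-2,3,4-trimethoxybenzene F5 by a Wittig-type reaction of the dibromomethylene ylide. Treatment of F5 with n-BuLi (2.2 equiv, THF, −78 °C; aq NH4Cl), by bromine–lithium exchange and Fritsch–Buttenberg–Wiechell rearrangement, comes back to the route at 4.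

**Further compounds**
F1 | step 3 | 2-hydroxy-4,5-dimethoxybenzaldehyde | COc1cc(O)c(C=O)cc1OC
F2 | step 3 | rac-2-[1-hydroxy-3-(2,3,4-trimethoxyphenyl)prop-2-yn-1-yl]-4,5-dimethoxyphenol | COc1cc(O)c(C(O)C#Cc2ccc(OC)c(OC)c2OC)cc1OC
F3 | step 1 | 3,4-dimethoxyphenyl acetate | COc1ccc(OC(C)=O)cc1OC
F4 | step 1 | 2-iodo-4,5-dimethoxyphenyl acetate | COc1cc(I)c(OC(C)=O)cc1OC
F5 | step 2 | 1-(2,2-dibromoethenyl)-2,3,4-trimethoxybenzene | COc1ccc(C=C(Br)Br)c(OC)c1OC
A1 | direct plan | 1-(2-hydroxy-4,5-dimethoxyphenyl)ethan-1-one | CC(=O)c1cc(OC)c(OC)cc1O
A2 | direct plan | 6,7-dimethoxy-4H-chromen-4-one | COc1cc2occc(=O)c2cc1OC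
A3 | direct plan | (6,7-dimethoxy-4-oxo-4H-chromen-2-yl)zinc chloride | COc1cc2oc([Zn]Cl)cc(=O)c2cc1OC
A4 | direct plan | 1-iodo-2,3,4-trimethoxybenzene | COc1ccc(I)c(OC)c1OC
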